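Ring B is disconnected between C6 and C7. C6 bears the acyloxy oxygen and C7 sits β to the C12 carbonyl, so both are acceptor carbons and no polar pairing joins them; an acyl radical at C6 adding to an acrylate terminus at C7 does. A single decatungstate-photocatalysed hydroacylation therefore converts a ring A aldehyde carrying an itaconate arm on quaternary C10 into the trans-fused 6-oxodrimane diester, closing ring B and installing the C6 ketone that later delivers the 7-ene, the 6β-ester and a regiodefined C9 hydroxylation. The precursor, a 6,7-seco-drimane with a C11 tert-butyl and a C12 methyl ester, comes from enantioselectively allylated 2,2,6-trimethylcyclohexanone.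

Key step: step 12

Remark (numbering): drimane numbering (C1–C15) is used for all intermediates, including the monocyclic ones.
Remark (stereochemistry): C5 (from step 6) and C9 (from step 8) are not controlled at the seco stage; compounds 8–17 are drawn as one epimer and are carried together with their C5/C9 epimers, which converge in steps 12 and 15.
Remark (target): 29 is taken as the open hydroxy acid–aldehyde written in the target SMILES.

Step 1
Reactants: 1 2,2,6-trimethylcyclohexanone; 2 allyl chloroformate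
Product: 3 allyl 2,6,6-trimethylcyclohex-1-en-1-yl carbonate
Conditions: LiN(SiMe3)2, THF, 0 °C; then 2, −78 → 23 °C
Reagents that add atoms: none
Why: The only enolisable position gives a tetrasubstituted lithium enolate whose hindered carbon should favour O-acylation by the chloroformate (enol carbonate formation).

Step 2
Reactants: 3 allyl 2,6,6-trimethylcyclohex-1-en-1-yl carbonate
Product: 4 (R)-2-allyl-2,6,6-trimethylcyclohexanone
Conditions: Pd2(dba)3 (2.5 mol%), (R)-4-tert-butyl-2-(2-diphenylphosphinophenyl)-4,5-dihydrooxazole (6 mol%), THF, 25 °C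
Reagents that add atoms: none
Why: Decarboxylative asymmetric allylic alkylation (Tsuji type), in which zerovalent palladium ionises the allyl carbonate, CO2 is lost and the enolate–allyl pair recombines inside the chiral P,N-ligand sphere to set the C10 quaternary centre; the (R)-ligand is chosen by analogy with the (S)-ligand/(S)-α-allyl-α-methylcyclohexanone pairing.

Step 3
Reactants: 4 (R)-2-allyl-2,6,6-trimethylcyclohexanone
Product: 5 2-[(1R)-1,3,3-trimethyl-2-oxocyclohexyl]acetic acid
Conditions: RuCl3·xH2O (2 mol%), NaIO4, CCl4/MeCN/H2O, 23 °C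
Reagents that add atoms: sodium periodate, [Na+].[O-]I(=O)(=O)=O; water, O
Why: Catalytically generated RuO4 cleaves the terminal alkene to the carboxylic acid with loss of the terminal carbon (oxidative alkene cleavage), and the non-enolisable ketone and the quaternary centre are inert.

Step 4
Reactants: 5 2-[(1R)-1,3,3-trimethyl-2-oxocyclohexyl]acetic acid
Product: 6 tert-butyl 2-[(1R)-1,3,3-trimethyl-2-oxocyclohexyl]acetate
Conditions: tert-butyl 2,2,2-trichloroacetimidate, BF3·OEt2 (cat.), CH2Cl2/cyclohexane, 23 °C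
Reagents that add atoms: tert-butyl 2,2,2-trichloroacetimidate, CC(C)(C)OC(=N)C(Cl)(Cl)Cl
Why: Acid-catalysed O-alkylation of the acid by the imidate (tert-butyl esterification) installs the C11 ester that should survive alkoxide, enolate and hydride steps and is removed last by acid.

Step 5
Reactants: 6 tert-butyl 2-[(1R)-1,3,3-trimethyl-2-oxocyclohexyl]acetate
Product: 7 tert-butyl 2-[(1R)-1,3,3-trimethyl-2-methylidenecyclohexyl]acetate
Conditions: Ph3PCH3Br, KOtBu, toluene, 100 °C
Reagents that add atoms: methyltriphenylphosphonium bromide, C[P+](c1ccccc1)(c1ccccc1)c1ccccc1.[Br-]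
Why: Wittig methylenation under hot, lithium-free conditions suits a ketone that cannot enolise, and tert-butoxide cannot degrade a tert-butyl ester because its attack is degenerate.

Step 6
Reactants: 7 tert-butyl 2-[(1R)-1,3,3-trimethyl-2-methylidenecyclohexyl]acetate
Product: 9 tert-butyl 2-[(1R,2S)-2-(hydroxymethyl)-1,3,3-trimethylcyclohexyl]acetate, via primary alkylborane 8 (not isolated)
Conditions: BH3·THF, THF, 0 → 23 °C; then NaOH, H2O2, 0 °C
Reagents that add atoms: hydrogen peroxide, OO
Why: Anti-Markovnikov hydroboration–oxidation places oxygen on the terminal carbon C6, and hydrogen should reach C5 on the face away from the syn-axial C4/C10 methyl groups (5S drawn), although either C5 epimer is usable because C5 is re-equilibrated in step 12.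

Step 7
Reactants: 9 tert-butyl 2-[(1R,2S)-2-(hydroxymethyl)-1,3,3-trimethylcyclohexyl]acetate
Product: 10 tert-butyl 2-[(1R,2S)-2-{[tert-butyl(dimethyl)silyl]oxymethyl}-1,3,3-trimethylcyclohexyl]acetate
Conditions: tBuMe2SiCl, imidazole, DMF, 23 °C
Reagents that add atoms: tert-butyldimethylsilyl chloride, CC(C)(C)[Si](C)(C)Cl
Why: Standard silylation of the primary alcohol masks O6 through the two enolate steps that follow.

Step 8
Reactants: 10 tert-butyl 2-[(1R,2S)-2-{[tert-butyl(dimethyl)silyl]oxymethyl}-1,3,3-trimethylcyclohexyl]acetate; 11 methyl bromoacetate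
Product: 12 1-tert-butyl 4-methyl (2S)-2-[(1S,2S)-2-{[tert-butyl(dimethyl)silyl]oxymethyl}-1,3,3-trimethylcyclohexyl]butanedioate (with its C9 epimer)
Conditions: LiN(iPr)2, THF, −78 °C; DMPU, 11, −78 → −20 °C
Reagents that add atoms: none
Why: The kinetic lithium enolate of the tert-butyl ester is alkylated (SN2) by the α-bromo ester to form C8–C9, and the uncontrolled C9 centre is harmless because C9 is planarised again in step 15.

Step 9
Reactants: 12 1-tert-butyl 4-methyl (2S)-2-[(1S,2S)-2-{[tert-butyl(dimethyl)silyl]oxymethyl}-1,3,3-trimethylcyclohexyl]butanedioate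
Product: 15 1-tert-butyl 4-methyl (2R)-2-[(1S,2S)-2-{[tert-butyl(dimethyl)silyl]oxymethyl}-1,3,3-trimethylcyclohexyl]-3-methylidenebutanedioate (with its C9 epimer), via Mannich base 13 (not isolated), via trimethylammonium iodide 14 (not isolated)
Conditions: LiN(iPr)2, THF, −78 °C; CH2=NMe2+ I−, −78 → 23 °C; MeI, CH2Cl2, 23 °C; DBU, 0 °C
Reagents that add atoms: N,N-dimethylmethyleneiminium iodide (Eschenmoser's salt), C=[N+](C)C.[I-]
Why: The base removes a proton from the unhindered C8 methylene rather than the neopentyl C9–H, the enolate is aminomethylated (Mannich reaction), and quaternisation followed by E1cB loss of trimethylamine should give the α-methylene ester (Eschenmoser methylenation).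

Step 10
Reactants: 15 1-tert-butyl 4-methyl (2R)-2-[(1S,2S)-2-{[tert-butyl(dimethyl)silyl]oxymethyl}-1,3,3-trimethylcyclohexyl]-3-methylidenebutanedioate
Product: 16 1-tert-butyl 4-methyl (2R)-2-[(1S,2S)-2-(hydroxymethyl)-1,3,3-trimethylcyclohexyl]-3-methylidenebutanedioate (with its C9 epimer)
Conditions: HF·pyridine, THF/pyridine, 0 → 23 °C
Reagents that add atoms: none
Why: Fluoride-mediated desilylation under buffered, weakly acidic conditions should neither isomerise the itaconate nor cleave the tert-butyl ester.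

Step 11
Reactants: 16 1-tert-butyl 4-methyl (2R)-2-[(1S,2S)-2-(hydroxymethyl)-1,3,3-trimethylcyclohexyl]-3-methylidenebutanedioate
Product: 17 1-tert-butyl 4-methyl (2R)-2-[(1S,2S)-2-formyl-1,3,3-trimethylcyclohexyl]-3-methylidenebutanedioate (6,7-seco precursor; with its C9 epimer)
Conditions: Dess–Martin periodinane, CH2Cl2, 0 → 23 °C
Reagents that add atoms: none
Why: Dess–Martin oxidation takes the primary alcohol to the aldehyde under neutral conditions without touching the acrylate.

Step 12
Reactants: 17 1-tert-butyl 4-methyl (2R)-2-[(1S,2S)-2-formyl-1,3,3-trimethylcyclohexyl]-3-methylidenebutanedioate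
Product: 19 11-tert-butyl 12-methyl (5S,8R,9S,10S)-6-oxodrimane-11,12-dioate, via crude epimeric keto diester 18 (not isolated)
Conditions: (nBu4N)4W10O32 (2 mol%), MeCN (0.02 M), 390 nm LEDs, Ar, 20 °C; then NaOMe (cat.), MeOH, 40 °C
Reagents that add atoms: none
Why: Excited decatungstate abstracts the formyl hydrogen of 17, the nucleophilic C6 acyl radical adds to the unsubstituted terminus C7 of the electron-poor itaconate, and the ester-stabilised tertiary C8 radical takes a hydrogen atom back from the reduced polyoxometalate, so no stoichiometric reagent is consumed. The closest known reactions are decatungstate-photocatalysed hydroacylation of acrylates and 6-endo cyclisations of acyl radicals onto α-substituted acrylates. Ring B closes 6-endo-trig, because the 5-exo mode would require attack at the fully substituted, polarity-mismatched C8 that carries the C12 ester. The new C8 centre is formed unselectively by hydrogen-atom return and is then placed equatorial (8α-ester) by methoxide equilibration, which should also converge C5 to the trans ring fusion (5α-H) and C9 to the 9β-ester around the fixed C10 centre; any residual C8/C9 epimer is inconsequential because both carbons are planarised in steps 13 and 15. The step needs formyl C–H abstraction over ring C–H abstraction and cyclisation over decarbonylation; the first is secured by the polarity match between the hydridic formyl hydrogen and the electrophilic oxo-radical catalyst, the second by the compressed tether at quaternary C10 and the activated acceptor, aided by ambient temperature and dilution.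

Step 13
Reactants: 19 11-tert-butyl 12-methyl (5S,8R,9S,10S)-6-oxodrimane-11,12-dioate
Product: 21 11-tert-butyl 12-methyl (5S,9R,10S)-6-oxodrim-7-ene-11,12-dioate, via trimethylsilyl enol ether 20 (not isolated)
Conditions: LiN(SiMe3)2, Me3SiCl, THF, −78 °C; then Pd(OAc)2 (1.1 equiv), MeCN, 23 °C
Reagents that add atoms: none
Why: Kinetic deprotonation at the unhindered C7 methylene gives the 6-ene silyl enol ether, and Saegusa–Ito oxidation (palladation at C7, β-hydride loss of the ester-activated H8) should give the 7-en-6-one.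

Step 14
Reactants: 21 11-tert-butyl 12-methyl (5S,9R,10S)-6-oxodrim-7-ene-11,12-dioate
Product: 22 11-tert-butyl 12-methyl (5S,6R,9R,10S)-6-hydroxydrim-7-ene-11,12-dioate
Conditions: NaBH4, CeCl3·7H2O, MeOH, −40 °C
Reagents that add atoms: none
Why: Luche 1,2-reduction, in which hydride attacks C6 from the α face because the β face is shielded by the syn-axial C4β and C10 methyl groups, should give the 6β (6R) allylic alcohol.

Step 15
Reactants: 22 11-tert-butyl 12-methyl (5S,6R,9R,10S)-6-hydroxydrim-7-ene-11,12-dioate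
Product: 23 11-tert-butyl 12-methyl (5S,6R,9S,10S)-6,9-dihydroxydrim-7-ene-11,12-dioate
Conditions: KN(SiMe3)2 (2.3 equiv), THF, −78 °C; 3-phenyl-2-(phenylsulfonyl)oxaziridine, −78 °C; AcOH
Reagents that add atoms: 3-phenyl-2-(phenylsulfonyl)oxaziridine, O=S(=O)(c1ccccc1)N1OC1c1ccccc1
Why: With O6 held as its alkoxide (which also blocks γ-deprotonation at C6), the second equivalent of base forms the C11 ester dienolate, whose α-carbon C9 is hydroxylated by the N-sulfonyloxaziridine (enolate hydroxylation) on the α face, anti to the C10 methyl, to set 9S; reducing the ketone first removes the competing ketone-enolate site at C7.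

Step 16
Reactants: 23 11-tert-butyl 12-methyl (5S,6R,9S,10S)-6,9-dihydroxydrim-7-ene-11,12-dioate
Product: 24 tert-butyl (5S,6R,9S,10S)-6,9,12-trihydroxydrim-7-en-11-oate
Conditions: iBu2AlH (5 equiv), CH2Cl2, −78 °C; aq. potassium sodium tartrate
Reagents that add atoms: none
Why: Hydride reduction of the unhindered conjugated methyl ester to the allylic alcohol should proceed at −78 °C, while the tert-butyl ester on the fully substituted C9 is too hindered to react.

Step 17
Reactants: 24 tert-butyl (5S,6R,9S,10S)-6,9,12-trihydroxydrim-7-en-11-oate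
Product: 25 tert-butyl (5S,6R,9S,10S)-6,9-dihydroxy-12-oxodrim-7-en-11-oate
Conditions: TEMPO (10 mol%), PhI(OAc)2, CH2Cl2, 23 °C
Reagents that add atoms: none
Why: Oxoammonium (TEMPO) oxidation is selective for the primary allylic alcohol over the hindered secondary and the tertiary hydroxyl groups and should stop at the enal.

Step 18
Reactants: 25 tert-butyl (5S,6R,9S,10S)-6,9-dihydroxy-12-oxodrim-7-en-11-oate; 26 (2E,4E,6E)-octa-2,4,6-trienoic acid
Product: 28 tert-butyl (5S,6R,9S,10S)-9-hydroxy-6-[(2E,4E,6E)-octa-2,4,6-trienoyloxy]-12-oxodrim-7-en-11-oate, via mixed anhydride 27 (not isolated)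
Conditions: 26, 2,4,6-trichlorobenzoyl chloride, Et3N, THF, 23 °C; then 25, DMAP, toluene, 23 °C
Reagents that add atoms: none
Why: Yamaguchi esterification transfers the trienoyl group through DMAP to the secondary 6β-hydroxyl, the tertiary 9α-hydroxyl being unreactive, and the mild conditions should retain the all-E geometry.

Step 19
Reactants: 28 tert-butyl (5S,6R,9S,10S)-9-hydroxy-6-[(2E,4E,6E)-octa-2,4,6-trienoyloxy]-12-oxodrim-7-en-11-oate
Product: 29 ustusoic acid B
Conditions: CF3CO2H/CH2Cl2 (1:4), 0 °C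
Reagents that add atoms: none
Why: Acidolysis of the tert-butyl ester (E1 loss of isobutene) frees the C11 acid, and the electron-poor enal and the ester-bearing C9 disfavour ionisation of the allylic ester and of the tertiary alcohol.

Compound list
1 | 2,2,6-trimethylcyclohexanone (racemic) | CC1CCCC(C)(C)C1=O | starting material
2 | allyl chloroformate | C=CCOC(=O)Cl | starting material
3 | allyl 2,6,6-trimethylcyclohex-1-en-1-yl carbonate | C=CCOC(=O)OC1=C(C)CCCC1(C)C | intermediate
4 | (R)-2-allyl-2,6,6-trimethylcyclohexanone | C=CC[C@@]1(C)CCCC(C)(C)C1=O | intermediate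
5 | 2-[(1R)-1,3,3-trimethyl-2-oxocyclohexyl]acetic acid | OC(=O)C[C@@]1(C)CCCC(C)(C)C1=O | intermediate
6 | tert-butyl 2-[(1R)-1,3,3-trimethyl-2-oxocyclohexyl]acetate | CC(C)(C)OC(=O)C[C@@]1(C)CCCC(C)(C)C1=O | intermediate
7 | tert-butyl 2-[(1R)-1,3,3-trimethyl-2-methylidenecyclohexyl]acetate | CC(C)(C)OC(=O)C[C@@]1(C)CCCC(C)(C)C1=C | intermediate
8 | primary alkylborane of 7 (boron on C6; drawn as the monoalkylborane, 5S) | CC(C)(C)OC(=O)C[C@@]1(C)CCCC(C)(C)[C@@H]1CB | intermediate (not isolated)
9 | tert-butyl 2-[(1R,2S)-2-(hydroxymethyl)-1,3,3-trimethylcyclohexyl]acetate | CC(C)(C)OC(=O)C[C@@]1(C)CCCC(C)(C)[C@@H]1CO | intermediate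
10 | tert-butyl 2-[(1R,2S)-2-{[tert-butyl(dimethyl)silyl]oxymethyl}-1,3,3-trimethylcyclohexyl]acetate | CC(C)(C)OC(=O)C[C@@]1(C)CCCC(C)(C)[C@@H]1CO[Si](C)(C)C(C)(C)C | intermediate
11 | methyl bromoacetate | COC(=O)CBr | starting material
12 | 1-tert-butyl 4-methyl (2S)-2-[(1S,2S)-2-{[tert-butyl(dimethyl)silyl]oxymethyl}-1,3,3-trimethylcyclohexyl]butanedioate (drimane 5S,9S,10S; with C9 epimer) | COC(=O)C[C@H](C(=O)OC(C)(C)C)[C@@]1(C)CCCC(C)(C)[C@@H]1CO[Si](C)(C)C(C)(C)C | intermediate
13 | Mannich base: C8 (dimethylamino)methyl derivative of 12 (C8 epimers) | COC(=O)C(CN(C)C)[C@H](C(=O)OC(C)(C)C)[C@@]1(C)CCCC(C)(C)[C@@H]1CO[Si](C)(C)C(C)(C)C | intermediate (not isolated)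
14 | trimethylammonium iodide of 13 | COC(=O)C(C[N+](C)(C)C)[C@H](C(=O)OC(C)(C)C)[C@@]1(C)CCCC(C)(C)[C@@H]1CO[Si](C)(C)C(C)(C)C.[I-] | intermediate (not isolated)
15 | 1-tert-butyl 4-methyl (2R)-2-[(1S,2S)-2-{[tert-butyl(dimethyl)silyl]oxymethyl}-1,3,3-trimethylcyclohexyl]-3-methylidenebutanedioate (drimane 5S,9R,10S; with C9 epimer) | COC(=O)C(=C)[C@H](C(=O)OC(C)(C)C)[C@@]1(C)CCCC(C)(C)[C@@H]1CO[Si](C)(C)C(C)(C)C | intermediate
16 | 1-tert-butyl 4-methyl (2R)-2-[(1S,2S)-2-(hydroxymethyl)-1,3,3-trimethylcyclohexyl]-3-methylidenebutanedioate (with C9 epimer) | COC(=O)C(=C)[C@H](C(=O)OC(C)(C)C)[C@@]1(C)CCCC(C)(C)[C@@H]1CO | intermediate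
17 | 1-tert-butyl 4-methyl (2R)-2-[(1S,2S)-2-formyl-1,3,3-trimethylcyclohexyl]-3-methylidenebutanedioate (6,7-seco precursor; drimane 5S,9R,10S; with C9 epimer) | COC(=O)C(=C)[C@H](C(=O)OC(C)(C)C)[C@@]1(C)CCCC(C)(C)[C@@H]1C=O | intermediate
18 | 11-tert-butyl 12-methyl (10S)-6-oxodrimane-11,12-dioate as C5/C8/C9 epimer mixture | O=C1CC(C(=O)OC)C(C(=O)OC(C)(C)C)[C@@]2(C)CCCC(C)(C)C12 | intermediate (not isolated)
19 | 11-tert-butyl 12-methyl (5S,8R,9S,10S)-6-oxodrimane-11,12-dioate | O=C1C[C@@H](C(=O)OC)[C@H](C(=O)OC(C)(C)C)[C@@]2(C)CCCC(C)(C)[C@H]12 | intermediate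
20 | 6-(trimethylsilyloxy)drim-6-ene diester (silyl enol ether of 19) | C[Si](C)(C)OC1=C[C@@H](C(=O)OC)[C@H](C(=O)OC(C)(C)C)[C@@]2(C)CCCC(C)(C)[C@H]12 | intermediate (not isolated)
21 | 11-tert-butyl 12-methyl (5S,9R,10S)-6-oxodrim-7-ene-11,12-dioate | O=C1C=C(C(=O)OC)[C@H](C(=O)OC(C)(C)C)[C@@]2(C)CCCC(C)(C)[C@H]12 | intermediate
22 | 11-tert-butyl 12-methyl (5S,6R,9R,10S)-6-hydroxydrim-7-ene-11,12-dioate | O[C@@H]1C=C(C(=O)OC)[C@H](C(=O)OC(C)(C)C)[C@@]2(C)CCCC(C)(C)[C@H]12 | intermediate
23 | 11-tert-butyl 12-methyl (5S,6R,9S,10S)-6,9-dihydroxydrim-7-ene-11,12-dioate | O[C@@H]1C=C(C(=O)OC)[C@](O)(C(=O)OC(C)(C)C)[C@@]2(C)CCCC(C)(C)[C@H]12 | intermediate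
24 | tert-butyl (5S,6R,9S,10S)-6,9,12-trihydroxydrim-7-en-11-oate | O[C@@H]1C=C(CO)[C@](O)(C(=O)OC(C)(C)C)[C@@]2(C)CCCC(C)(C)[C@H]12 | intermediate
25 | tert-butyl (5S,6R,9S,10S)-6,9-dihydroxy-12-oxodrim-7-en-11-oate | O[C@@H]1C=C(C=O)[C@](O)(C(=O)OC(C)(C)C)[C@@]2(C)CCCC(C)(C)[C@H]12 | intermediate
26 | (2E,4E,6E)-octa-2,4,6-trienoic acid | C/C=C/C=C/C=C/C(=O)O | starting material
27 | (2E,4E,6E)-octa-2,4,6-trienoic 2,4,6-trichlorobenzoic anhydride | C/C=C/C=C/C=C/C(=O)OC(=O)c1c(Cl)cc(Cl)cc1Cl | intermediate (not isolated)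
28 | tert-butyl (5S,6R,9S,10S)-9-hydroxy-6-[(2E,4E,6E)-octa-2,4,6-trienoyloxy]-12-oxodrim-7-en-11-oate | C/C=C/C=C/C=C/C(=O)O[C@@H]1C=C(C=O)[C@](O)(C(=O)OC(C)(C)C)[C@@]2(C)CCCC(C)(C)[C@H]12 | intermediate
29 | ustusoic acid B, (5S,6R,9S,10S)-9-hydroxy-6-[(2E,4E,6E)-octa-2,4,6-trienoyloxy]-12-oxodrim-7-en-11-oic acid | C/C=C/C=C/C=C/C(=O)O[C@@H]1C=C(C=O)[C@](O)(C(=O)O)[C@@]2(C)CCCC(C)(C)[C@H]12 | target

Total step count: 19. Longest linear sequence: 19 steps (1 → 29); acid 26 is purchased and enters in step 18.

Steps most likely to fail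

Step 12. The hindered secondary acyl radical may lose CO before it closes ring B, or the excited catalyst may abstract ring C–H hydrogens unselectively, so that little of the bicyclic ketone forms. The fallback sets out from aldehyde 17 and generates the same radical in a chain process at low temperature. Pinnick oxidation (NaClO2, NaH2PO4, 2-methyl-2-butene, tBuOH/H2O) should give the carboxylic acid F1; PhSeSePh/PBu3 should convert it into the Se-phenyl selenoester F2; (Me3Si)3SiH with Et3B/air in benzene at 20 °C should then give the crude keto diester 18 by 6-endo acyl radical cyclisation, and methoxide equilibration as in step 12 returns to 19.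

Step 5. The bulky ylide may fail to add to a carbonyl flanked by two quaternary carbons, leaving 6 unchanged. The fallback sets out from allyl ketone 4, before the ester arm exists, and brings in C6 through a sulfur ylide and a 1,2-hydride shift instead of olefination and hydroboration. Dimethylsulfonium methylide (Me3S+ I−, nBuLi, THF, −10 °C; Corey–Chaykovsky reaction) should give the spiro-epoxide F3; BF3·OEt2 at −78 °C should rearrange it to the aldehyde F4 (Meinwald rearrangement); NaBH4 should give the primary alcohol F5; silylation as in step 7 the silyl ether F6; RuCl3/NaIO4 cleavage as in step 3 the acid F7; and esterification as in step 4 (imidate without Lewis acid) comes back to the route at 10.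

Step 15. Oxygen transfer may occur at the γ-carbon C7 of the dienolate, enolisation of the neopentyl C9–H may be incomplete, or facial selectivity may erode. The fallback sets out from enone 21 and installs the C9 oxygen by cycloaddition. LiN(SiMe3)2/tBuMe2SiCl should give the 6-silyloxy-6,8-diene F8; photo-oxygenation (O2, tetraphenylporphyrin, visible light, CH2Cl2, −78 °C) should add singlet oxygen across C6 and C9 on the α face to give the endoperoxide F9; thiourea reduction followed by HF·pyridine should give the 9α-hydroxy-7-en-6-one F10; and Luche reduction as in step 14 comes back to the route at 23.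

Further compounds
F1 | step 12 | (1S,2S)-2-[(2R)-1-tert-butoxy-4-methoxy-3-methylidene-1,4-dioxobutan-2-yl]-2,6,6-trimethylcyclohexanecarboxylic acid (acid from 17) | COC(=O)C(=C)[C@H](C(=O)OC(C)(C)C)[C@@]1(C)CCCC(C)(C)[C@@H]1C(=O)O
F2 | step 12 | Se-phenyl selenoester of F1 | COC(=O)C(=C)[C@H](C(=O)OC(C)(C)C)[C@@]1(C)CCCC(C)(C)[C@@H]1C(=O)[Se]c1ccccc1
F3 | step 5 | (4R)-4-allyl-4,8,8-trimethyl-1-oxaspiro[2.5]octane (spiro carbon epimers) | C=CC[C@@]1(C)CCCC(C)(C)C12CO2
F4 | step 5 | (1S,2R)-2-allyl-2,6,6-trimethylcyclohexanecarbaldehyde | C=CC[C@@]1(C)CCCC(C)(C)[C@@H]1C=O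
F5 | step 5 | [(1S,2R)-2-allyl-2,6,6-trimethylcyclohexyl]methanol | C=CC[C@@]1(C)CCCC(C)(C)[C@@H]1CO
F6 | step 5 | tert-butyldimethylsilyl ether of F5 | C=CC[C@@]1(C)CCCC(C)(C)[C@@H]1CO[Si](C)(C)C(C)(C)C
F7 | step 5 | 2-[(1R,2S)-2-{[tert-butyl(dimethyl)silyl]oxymethyl}-1,3,3-trimethylcyclohexyl]acetic acid | OC(=O)C[C@@]1(C)CCCC(C)(C)[C@@H]1CO[Si](C)(C)C(C)(C)C
F8 | step 15 | 11-tert-butyl 12-methyl (5S,10S)-6-(tert-butyldimethylsilyloxy)drima-6,8-diene-11,12-dioate | CC(C)(C)[Si](C)(C)OC1=CC(C(=O)OC)=C(C(=O)OC(C)(C)C)[C@@]2(C)CCCC(C)(C)[C@H]12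
F9 | step 15 | 6α,9α-epidioxy-6β-(tert-butyldimethylsilyloxy)drim-7-ene-11,12-dioate (endoperoxide of F8) | CC(C)(C)[Si](C)(C)O[C@]1(OO2)C=C(C(=O)OC)[C@]2(C(=O)OC(C)(C)C)[C@@]3(C)CCCC(C)(C)[C@H]13
F10 | step 15 | 11-tert-butyl 12-methyl (5S,9S,10S)-9-hydroxy-6-oxodrim-7-ene-11,12-dioate | O=C1C=C(C(=O)OC)[C@](O)(C(=O)OC(C)(C)C)[C@@]2(C)CCCC(C)(C)[C@H]12
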